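All runs were computed for substances that don't exist.

- A small charge of enzyme, 16 µM, makes target from starting material and the dosed second substrate, and in the spring run target trails the dose. I carry one quantity, the wait: second substrate standing in the flask divided by the rate at which target forms, the time constant of a pseudo-first-order step.

the same everywhere: enzyme 16 µM
- spring: starting material 0.10 M; second substrate 0.050 M (fed, over 4.0 h); run made earlier; the fed solution adds 0.10 times the starting volume
- flask: starting material 0.050 M; second substrate 0.0500 M (fed, over 4.0 h); the fed solution adds 0.10 times the starting volume; time 4.0 h

spring run (percent of the starting material charged)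

| time / min | target / % | starting material / % |
|---|---|---|
| 12.0 | 0 | 100.0 |
| 25.0 | 1.0 | 99.5 |
| 40.0 | 1.5 | 98.1 |
| 50.0 | 2.2 | 98.0 |
| 60.0 | 3.3 | 97.3 |
| 80.0 | 5.1 | 94.6 |

(scatter of a reading: 0.5 percentage points)

1. amount of target in percent of the starting material charged, at 50 min, 2.0 h and 4.0 h

- charges are per starting volume, the dose included; the dosed solution carries all of it
- the numbers in the tables scatter by 0.5 percentage points (one standard deviation)
- a reading or a percentage of target counts all its forms, free or not

- Which numbers must I know well? Enzyme, dosing time, feed volume and the charge of second substrate are the same in both flasks, so they cancel when I carry the wait across.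
- The scatter on the last spring reading is worth 0.0406 in powers of ten. Starting material differs between the flasks by 0.301, which is more, so that is the number that matters. In the spring run starting material is still read at 94.6% at 80.0 min, so those readings barely show its effect.
- Early on, the standing second substrate grows with time, so target grows with the square of time. The wait is then dose rate times time squared over twice the target, less a third of the time. The spring reading of 5.1% at 80.0 min gives 1.73 h.
- If starting material has no effect, this wait holds in the new flask and target at 4.0 h is 61.0%. If the rate follows starting material, the wait doubles and target is 40.7%.
- I take the middle in logarithms, 2.45 h, which gives 3.17%, 15.8% and 50.7%.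
- The forecast, lower than mine, says 2.5%, 12% and 36%, shaded upward “to allow for partial saturation”.
- The flask gives 3.72%, 16.1% and 43.0%.

    starting material + enzyme ⇌ starting complex (K = 21.0 M⁻¹, k = 94000 M⁻¹ h⁻¹)
    second substrate + starting complex ⇌ ternary complex (K = 9.50 M⁻¹, k = 1.20 × 10⁵ M⁻¹ h⁻¹)
    ternary complex → enzyme + target (k = 16000 h⁻¹)
    crystals ⇌ target, rate k4*(cs4 - [target]) while solid is left; crystals form when [target] > cs4 (solubility = 0.690 mM, k = 25.0 h⁻¹)
    second substrate ⇌ dormant form (K = 0.280, k = 0.120 h⁻¹)

- In this flask the wait reads 2.06 h at 50 min, against 1.73 h from the spring reading, and 2.96 h between 2.0 h and 4.0 h, which is longer. Target stands at 43.0% at 4.0 h partly because starting complex falls back to starting material and enzyme, and partly because the time is short. Without that falling back the same flask reaches 63.0% at 4.0 h, and as it is, this flask holds 95.7% of target at 40.0 h.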